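**Plan**

Chain numbering: C1 is the ketone carbon and C18 the methyl end; the target is (6Z,9R,10E,12Z,15Z).
Retrosynthetic cuts, in order: the three O–Si bonds; C12=C13 (Z-Wittig, C13–C18 from cis-3-hexen-1-ol); C10=C11 (two-carbon ylide); aryl–C1 (aryllithium plus aldehyde, then oxidation); last, C5–C6 and C7–C8 on either side of the C6=C7 alkene.
The last cut rests on one feature: the Z-alkene C6=C7 is separated from the C9 carbinol only by the methylene C8, so C6/C7 can be acetylene placed between a C1–C5 organocopper and a C8–C10 glycidyl ether. The benzene ring, the only ring, is bought; no ring is formed.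
Forward: three-component union to C1–C10; aryl ketone built at C1 while only acid-tolerant groups are present; phenol acetals exchanged for silyl ethers; C10 extended to the E,Z,Z-triene by two Wittig reactions; fluoride then removes all silyl groups, so no acid meets the dienyl carbinol.
Stereochemistry: C9 (R) comes from (S)-glycidol and is never touched; C6=C7 Z from syn-carbocupration; C10=C11 E from a stabilised ylide; C12=C13 Z from a non-stabilised ylide; C15=C16 Z from cis-3-hexen-1-ol.

Key step: step 3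

Remark: O-benzylation changes the descriptor of the epoxide carbon from S (in 1) to R (in 2) only because the CIP ranking of its two CH2O neighbours is reversed; the same spatial arrangement is 9R in the target.
Remark: 3, 5, 11, 20 and 22 are taken as purchasable; Grignard reagent 4 is used as a titrated ether solution.
Abbreviations: PMB = 4-methoxybenzyl, MOM = methoxymethyl, TBS = tert-butyldimethylsilyl, TBDPS = tert-butyldiphenylsilyl, DDQ = 2,3-dichloro-5,6-dicyano-1,4-benzoquinone.

**Route**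

Step 1
Reactants: 1 (S)-glycidol
Product: 2 (R)-glycidyl 4-methoxybenzyl ether
Conditions: NaH, PMBCl, Bu4NI (cat.), THF/DMF, 0 °C → rt
Reagents that add atoms: 4-methoxybenzyl chloride, COc1ccc(CCl)cc1
Why: Williamson etherification, in which the sodium alkoxide of 1 displaces the benzylic chloride (iodide-catalysed SN2) without touching the epoxide carbon, and the Payne rearrangement of glycidol is degenerate, so the configuration is kept.

Step 2
Reactants: 3 2-(4-bromobutyl)-1,3-dioxolane
Product: 4 4-(1,3-dioxolan-2-yl)butylmagnesium bromide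
Conditions: Mg, BrCH2CH2Br (cat.), Et2O, 35 °C
Reagents that add atoms: magnesium, [Mg]
Why: Grignard formation by insertion of magnesium into the primary C–Br bond, the cyclic acetal being inert to organomagnesium reagents.

Step 3
Reactants: 4 4-(1,3-dioxolan-2-yl)butylmagnesium bromide, 5 acetylene, 2 (R)-glycidyl 4-methoxybenzyl ether
Product: 8 (2R,4Z)-9-(1,3-dioxolan-2-yl)-1-[(4-methoxybenzyl)oxy]non-4-en-2-ol, via bromomagnesium dialkylcuprate 6 (not isolated), via bromomagnesium Z-dialkenylcuprate 7 (not isolated)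
Conditions: 4 (2 equiv), CuBr·SMe2 (1 equiv), Et2O/Me2S, −40 °C; 5 (2 equiv), −50 → −25 °C; 2 (0.8 equiv), THF, −40 → −10 °C; aq NH4Cl
Reagents that add atoms: none
Why: Two equivalents of 4 and CuBr·SMe2 form homocuprate 6, whose carbon–copper bonds add across acetylene through a four-centre syn transition state, so that the C1–C5 chain and copper are cis in alkenylcuprate 7 (C5–C6 bond), and 7 then opens epoxide 2 by SN2 attack at its CH2 carbon with retention of the alkene geometry (C7–C8 bond). The closest known reaction type is the Normant carbocupration of acetylene to Z-alkenylcuprates followed by their alkylation with terminal epoxides to Z-homoallylic alcohols. No ring is closed and no new stereocentre is created: the C9 carbinol is the substituted epoxide carbon of 2, which is not attacked, so its configuration is carried over unchanged. The step needs Z geometry, a single acetylene insertion and terminal epoxide opening; the first is secured by the syn mechanism, the second by a measured volume of acetylene at or below −25 °C (alkenylcopper species insert acetylene far more slowly than alkylcopper species), and the third by the steric bias of the monosubstituted, ether-activated epoxide. The dioxolane and the PMB ether are inert to the cuprate, so C1 and C10 emerge differentiated.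

Step 4
Reactants: 8 (2R,4Z)-9-(1,3-dioxolan-2-yl)-1-[(4-methoxybenzyl)oxy]non-4-en-2-ol
Product: 9 tert-butyl({(2R,4Z)-9-(1,3-dioxolan-2-yl)-1-[(4-methoxybenzyl)oxy]non-4-en-2-yl}oxy)diphenylsilane
Conditions: TBDPSCl, imidazole, DMAP (cat.), DMF, rt
Reagents that add atoms: tert-butyl(chloro)diphenylsilane, CC(C)(C)[Si](Cl)(c1ccccc1)c1ccccc1
Why: Imidazole-mediated silylation of the only free hydroxyl, with TBDPS chosen because it should survive the two later acid steps and the aryllithium addition and still fall to fluoride at the end.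

Step 5
Reactants: 9 tert-butyl({(2R,4Z)-9-(1,3-dioxolan-2-yl)-1-[(4-methoxybenzyl)oxy]non-4-en-2-yl}oxy)diphenylsilane
Product: 10 (6Z,9R)-9-[(tert-butyldiphenylsilyl)oxy]-10-[(4-methoxybenzyl)oxy]dec-6-enal
Conditions: 1 M aq HCl, THF, rt
Reagents that add atoms: water, O
Why: Acid-catalysed acetal hydrolysis, placed here because the molecule still holds nothing more acid-sensitive than an isolated Z-alkene, a PMB ether and a TBDPS ether, all of which tolerate dilute aqueous acid at room temperature.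

Step 6
Reactants: 11 5-methoxyresorcinol
Product: 12 1-methoxy-3,5-bis(methoxymethoxy)benzene
Conditions: MOMCl, iPr2NEt, CH2Cl2, 0 °C → rt
Reagents that add atoms: chloromethyl methyl ether, COCCl
Why: Double O-alkylation of the phenols with an α-chloro ether installs two chelating acetal groups that direct the following ortho-lithiation to the carbon between them.

Step 7
Reactants: 12 1-methoxy-3,5-bis(methoxymethoxy)benzene, 10 (6Z,9R)-9-[(tert-butyldiphenylsilyl)oxy]-10-[(4-methoxybenzyl)oxy]dec-6-enal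
Product: 14 (6Z,9R)-9-[(tert-butyldiphenylsilyl)oxy]-1-[4-methoxy-2,6-bis(methoxymethoxy)phenyl]-10-[(4-methoxybenzyl)oxy]dec-6-en-1-ol (both C1 epimers), via aryllithium 13 (not isolated)
Conditions: 12 (1.3 equiv), n-BuLi, THF, 0 °C; then 10, −78 °C; aq NH4Cl
Reagents that add atoms: none
Why: Directed ortho-metalation removes the proton flanked by the two OMOM groups, and the resulting aryllithium adds to the aldehyde at −78 °C faster than it enolises it (1,2-addition); the new C1 carbinol centre is uncontrolled, which is irrelevant because it is oxidised in step 8.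

Step 8
Reactants: 14 (6Z,9R)-9-[(tert-butyldiphenylsilyl)oxy]-1-[4-methoxy-2,6-bis(methoxymethoxy)phenyl]-10-[(4-methoxybenzyl)oxy]dec-6-en-1-ol
Product: 15 (6Z,9R)-9-[(tert-butyldiphenylsilyl)oxy]-1-[4-methoxy-2,6-bis(methoxymethoxy)phenyl]-10-[(4-methoxybenzyl)oxy]dec-6-en-1-one
Conditions: Dess–Martin periodinane, CH2Cl2, rt
Reagents that add atoms: none
Why: Dess–Martin oxidation of the hindered benzylic carbinol to the aryl ketone under neutral conditions that should leave the Z-alkene, the PMB ether, the MOM acetals and the silyl ether untouched and that erase the uncontrolled C1 centre.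

Step 9
Reactants: 15 (6Z,9R)-9-[(tert-butyldiphenylsilyl)oxy]-1-[4-methoxy-2,6-bis(methoxymethoxy)phenyl]-10-[(4-methoxybenzyl)oxy]dec-6-en-1-one
Product: 16 (6Z,9R)-9-[(tert-butyldiphenylsilyl)oxy]-1-(2,6-dihydroxy-4-methoxyphenyl)-10-[(4-methoxybenzyl)oxy]dec-6-en-1-one
Conditions: HCl (1.25 M in MeOH), THF, rt → 40 °C
Reagents that add atoms: none
Why: Acid-catalysed methanolysis of the two aryl MOM acetals (acetal exchange to dimethoxymethane), a routine operation on MOM-protected acylphloroglucinols, is carried out before any dienyl carbinol exists, and the alkyl PMB ether and the secondary TBDPS ether are markedly more stable to dilute methanolic HCl.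

Step 10
Reactants: 16 (6Z,9R)-9-[(tert-butyldiphenylsilyl)oxy]-1-(2,6-dihydroxy-4-methoxyphenyl)-10-[(4-methoxybenzyl)oxy]dec-6-en-1-one
Product: 17 (6Z,9R)-1-{2,6-bis[(tert-butyldimethylsilyl)oxy]-4-methoxyphenyl}-9-[(tert-butyldiphenylsilyl)oxy]-10-[(4-methoxybenzyl)oxy]dec-6-en-1-one
Conditions: TBSCl, imidazole, DMAP (cat.), DMF, 40 °C
Reagents that add atoms: tert-butyl(chloro)dimethylsilane, CC(C)(C)[Si](C)(C)Cl
Why: Silylation of both hydrogen-bonded phenols exchanges the acid-labile acetals for aryl silyl ethers, which should survive the oxidations and both Wittig reactions and leave with fluoride at or below room temperature.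

Step 11
Reactants: 17 (6Z,9R)-1-{2,6-bis[(tert-butyldimethylsilyl)oxy]-4-methoxyphenyl}-9-[(tert-butyldiphenylsilyl)oxy]-10-[(4-methoxybenzyl)oxy]dec-6-en-1-one
Product: 18 (6Z,9R)-1-{2,6-bis[(tert-butyldimethylsilyl)oxy]-4-methoxyphenyl}-9-[(tert-butyldiphenylsilyl)oxy]-10-hydroxydec-6-en-1-one
Conditions: DDQ, CH2Cl2/pH 7 buffer, 0 °C → rt
Reagents that add atoms: none
Why: Oxidative PMB ether cleavage, in which DDQ abstracts hydride from the 4-methoxybenzylic position and water hydrolyses the oxocarbenium ion to anisaldehyde and the primary alcohol, while the acylated arene has no benzylic C–H and the silyl ethers are inert.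

Step 12
Reactants: 18 (6Z,9R)-1-{2,6-bis[(tert-butyldimethylsilyl)oxy]-4-methoxyphenyl}-9-[(tert-butyldiphenylsilyl)oxy]-10-hydroxydec-6-en-1-one
Product: 19 (2R,4Z)-10-{2,6-bis[(tert-butyldimethylsilyl)oxy]-4-methoxyphenyl}-2-[(tert-butyldiphenylsilyl)oxy]-10-oxodec-4-enal
Conditions: Dess–Martin periodinane, CH2Cl2, 0 °C → rt
Reagents that add atoms: none
Why: Dess–Martin oxidation of the primary alcohol to the α-silyloxy aldehyde under non-basic conditions that should not epimerise C9, the crude aldehyde being used at once.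

Step 13
Reactants: 19 (2R,4Z)-10-{2,6-bis[(tert-butyldimethylsilyl)oxy]-4-methoxyphenyl}-2-[(tert-butyldiphenylsilyl)oxy]-10-oxodec-4-enal, 20 (triphenylphosphoranylidene)acetaldehyde
Product: 21 (2E,4R,6Z)-12-{2,6-bis[(tert-butyldimethylsilyl)oxy]-4-methoxyphenyl}-4-[(tert-butyldiphenylsilyl)oxy]-12-oxododeca-2,6-dienal
Conditions: toluene, 80 °C
Reagents that add atoms: none
Why: Wittig reaction with a stabilised formyl ylide, which reacts with the aldehyde but not with the hindered aryl ketone, gives the E-enal (C10=C11) and is too weakly basic to enolise the C9 centre.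

Step 14
Reactants: 22 cis-3-hexen-1-ol
Product: 23 (3Z)-1-iodohex-3-ene
Conditions: I2, PPh3, imidazole, CH2Cl2, 0 °C → rt
Reagents that add atoms: iodine, II
Why: Appel-type iodination, in which iodide displaces the alkoxyphosphonium ion of the primary alcohol by SN2 without touching the Z-alkene.

Step 15
Reactants: 23 (3Z)-1-iodohex-3-ene
Product: 24 [(3Z)-hex-3-en-1-yl]triphenylphosphonium iodide
Conditions: PPh3, MeCN, 80 °C
Reagents that add atoms: triphenylphosphine, c1ccc(cc1)P(c1ccccc1)c1ccccc1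
Why: Quaternisation of triphenylphosphine by the primary iodide (SN2) gives the phosphonium salt with the homoallylic Z-alkene unchanged.

Step 16
Reactants: 24 [(3Z)-hex-3-en-1-yl]triphenylphosphonium iodide, 21 (2E,4R,6Z)-12-{2,6-bis[(tert-butyldimethylsilyl)oxy]-4-methoxyphenyl}-4-[(tert-butyldiphenylsilyl)oxy]-12-oxododeca-2,6-dienal
Product: 26 (6Z,9R,10E,12Z,15Z)-1-{2,6-bis[(tert-butyldimethylsilyl)oxy]-4-methoxyphenyl}-9-[(tert-butyldiphenylsilyl)oxy]octadeca-6,10,12,15-tetraen-1-one, via phosphorus ylide 25 (not isolated)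
Conditions: 24 (1.5 equiv), NaN(SiMe3)2 (1.4 equiv), THF, −78 → 0 °C; then 21, −78 → −20 °C; pH 7 buffer
Reagents that add atoms: none
Why: Z-selective Wittig olefination, in which the non-stabilised ylide made with a lithium-free amide base adds to the enal at −78 °C through a kinetically formed cis-oxaphosphetane and so sets C12=C13 as Z, while the aldehyde reacts far faster than the di-ortho-substituted aryl ketone and the C15=C16 geometry is carried in from 22.

Step 17
Reactants: 26 (6Z,9R,10E,12Z,15Z)-1-{2,6-bis[(tert-butyldimethylsilyl)oxy]-4-methoxyphenyl}-9-[(tert-butyldiphenylsilyl)oxy]octadeca-6,10,12,15-tetraen-1-one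
Product: 27 (6Z,9R,10E,12Z,15Z)-1-(2,6-dihydroxy-4-methoxyphenyl)-9-hydroxyoctadeca-6,10,12,15-tetraen-1-one
Conditions: Bu4NF, THF, 0 °C → rt; pH 7 buffer
Reagents that add atoms: none
Why: Fluoride-induced desilylation should cleave the two aryl TBS ethers at once and the allylic TBDPS ether more slowly at room temperature, under mildly basic conditions that neither ionise the dienyl carbinol nor isomerise the polyene.

**Compound list**

1 | (S)-glycidol, (2S)-oxiran-2-ylmethanol | OC[C@H]1CO1 | starting material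
2 | (R)-glycidyl 4-methoxybenzyl ether, (2R)-2-{[(4-methoxybenzyl)oxy]methyl}oxirane | COc1ccc(COC[C@H]2CO2)cc1 | intermediate
3 | 2-(4-bromobutyl)-1,3-dioxolane | BrCCCCC1OCCO1 | starting material
4 | 4-(1,3-dioxolan-2-yl)butylmagnesium bromide | Br[Mg]CCCCC1OCCO1 | intermediate
5 | acetylene | C#C | starting material
6 | bromomagnesium bis[4-(1,3-dioxolan-2-yl)butyl]cuprate (not isolated) | Br[Mg+].C1COC(CCCC[Cu-]CCCCC2OCCO2)O1 | intermediate
7 | bromomagnesium bis[(1Z)-6-(1,3-dioxolan-2-yl)hex-1-en-1-yl]cuprate (not isolated) | Br[Mg+].C1COC(CCCC/C=C\[Cu-]/C=C\CCCCC2OCCO2)O1 | intermediate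
8 | (2R,4Z)-9-(1,3-dioxolan-2-yl)-1-[(4-methoxybenzyl)oxy]non-4-en-2-ol | COc1ccc(COC[C@H](O)C/C=C\CCCCC2OCCO2)cc1 | intermediate
9 | tert-butyl({(2R,4Z)-9-(1,3-dioxolan-2-yl)-1-[(4-methoxybenzyl)oxy]non-4-en-2-yl}oxy)diphenylsilane | COc1ccc(COC[C@H](O[Si](c2ccccc2)(c2ccccc2)C(C)(C)C)C/C=C\CCCCC2OCCO2)cc1 | intermediate
10 | (6Z,9R)-9-[(tert-butyldiphenylsilyl)oxy]-10-[(4-methoxybenzyl)oxy]dec-6-enal | COc1ccc(COC[C@H](O[Si](c2ccccc2)(c2ccccc2)C(C)(C)C)C/C=C\CCCCC=O)cc1 | intermediate
11 | 5-methoxyresorcinol, 5-methoxybenzene-1,3-diol | COc1cc(O)cc(O)c1 | starting material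
12 | 1-methoxy-3,5-bis(methoxymethoxy)benzene | COCOc1cc(OC)cc(OCOC)c1 | intermediate
13 | [4-methoxy-2,6-bis(methoxymethoxy)phenyl]lithium (not isolated) | [Li]c1c(OCOC)cc(OC)cc1OCOC | intermediate
14 | (6Z,9R)-9-[(tert-butyldiphenylsilyl)oxy]-1-[4-methoxy-2,6-bis(methoxymethoxy)phenyl]-10-[(4-methoxybenzyl)oxy]dec-6-en-1-ol, both C1 epimers | COCOc1cc(OC)cc(OCOC)c1C(O)CCCC/C=C\C[C@@H](O[Si](c1ccccc1)(c1ccccc1)C(C)(C)C)COCc1ccc(OC)cc1 | intermediate
15 | (6Z,9R)-9-[(tert-butyldiphenylsilyl)oxy]-1-[4-methoxy-2,6-bis(methoxymethoxy)phenyl]-10-[(4-methoxybenzyl)oxy]dec-6-en-1-one | COCOc1cc(OC)cc(OCOC)c1C(=O)CCCC/C=C\C[C@@H](O[Si](c1ccccc1)(c1ccccc1)C(C)(C)C)COCc1ccc(OC)cc1 | intermediate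
16 | (6Z,9R)-9-[(tert-butyldiphenylsilyl)oxy]-1-(2,6-dihydroxy-4-methoxyphenyl)-10-[(4-methoxybenzyl)oxy]dec-6-en-1-one | COc1cc(O)c(C(=O)CCCC/C=C\C[C@@H](O[Si](c2ccccc2)(c2ccccc2)C(C)(C)C)COCc2ccc(OC)cc2)c(O)c1 | intermediate
17 | (6Z,9R)-1-{2,6-bis[(tert-butyldimethylsilyl)oxy]-4-methoxyphenyl}-9-[(tert-butyldiphenylsilyl)oxy]-10-[(4-methoxybenzyl)oxy]dec-6-en-1-one | COc1cc(O[Si](C)(C)C(C)(C)C)c(C(=O)CCCC/C=C\C[C@@H](O[Si](c2ccccc2)(c2ccccc2)C(C)(C)C)COCc2ccc(OC)cc2)c(O[Si](C)(C)C(C)(C)C)c1 | intermediate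
18 | (6Z,9R)-1-{2,6-bis[(tert-butyldimethylsilyl)oxy]-4-methoxyphenyl}-9-[(tert-butyldiphenylsilyl)oxy]-10-hydroxydec-6-en-1-one | COc1cc(O[Si](C)(C)C(C)(C)C)c(C(=O)CCCC/C=C\C[C@@H](O[Si](c2ccccc2)(c2ccccc2)C(C)(C)C)CO)c(O[Si](C)(C)C(C)(C)C)c1 | intermediate
19 | (2R,4Z)-10-{2,6-bis[(tert-butyldimethylsilyl)oxy]-4-methoxyphenyl}-2-[(tert-butyldiphenylsilyl)oxy]-10-oxodec-4-enal | COc1cc(O[Si](C)(C)C(C)(C)C)c(C(=O)CCCC/C=C\C[C@@H](O[Si](c2ccccc2)(c2ccccc2)C(C)(C)C)C=O)c(O[Si](C)(C)C(C)(C)C)c1 | intermediate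
20 | (triphenylphosphoranylidene)acetaldehyde | O=CC=P(c1ccccc1)(c1ccccc1)c1ccccc1 | starting material
21 | (2E,4R,6Z)-12-{2,6-bis[(tert-butyldimethylsilyl)oxy]-4-methoxyphenyl}-4-[(tert-butyldiphenylsilyl)oxy]-12-oxododeca-2,6-dienal | COc1cc(O[Si](C)(C)C(C)(C)C)c(C(=O)CCCC/C=C\C[C@@H](O[Si](c2ccccc2)(c2ccccc2)C(C)(C)C)/C=C/C=O)c(O[Si](C)(C)C(C)(C)C)c1 | intermediate
22 | cis-3-hexen-1-ol, (3Z)-hex-3-en-1-ol | CC/C=C\CCO | starting material
23 | (3Z)-1-iodohex-3-ene | CC/C=C\CCI | intermediate
24 | [(3Z)-hex-3-en-1-yl]triphenylphosphonium iodide | CC/C=C\CC[P+](c1ccccc1)(c1ccccc1)c1ccccc1.[I-] | intermediate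
25 | [(3Z)-hex-3-en-1-ylidene]triphenylphosphorane (not isolated) | CC/C=C\CC=P(c1ccccc1)(c1ccccc1)c1ccccc1 | intermediate
26 | (6Z,9R,10E,12Z,15Z)-1-{2,6-bis[(tert-butyldimethylsilyl)oxy]-4-methoxyphenyl}-9-[(tert-butyldiphenylsilyl)oxy]octadeca-6,10,12,15-tetraen-1-one | COc1cc(O[Si](C)(C)C(C)(C)C)c(C(=O)CCCC/C=C\C[C@@H](O[Si](c2ccccc2)(c2ccccc2)C(C)(C)C)/C=C/C=C\C/C=C\CC)c(O[Si](C)(C)C(C)(C)C)c1 | intermediate
27 | (6Z,9R,10E,12Z,15Z)-1-(2,6-dihydroxy-4-methoxyphenyl)-9-hydroxyoctadeca-6,10,12,15-tetraen-1-one | CC/C=C\C/C=C\C=C\[C@H](O)C/C=C\CCCCC(=O)c1c(O)cc(OC)cc1O | target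

**Step count and risks**

Total step count: 17.
Longest linear sequence: 13 steps (1, 3, 4, 5, 7, 8, 9, 10, 11, 12, 13, 16, 17, counted from 1; the branch from 3 through step 2 is equally long).

Steps most likely to fail:

1. Step 3. The alkenylcuprate is a sluggish nucleophile, so epoxide opening may be outrun by bromide attack promoted by MgBr2 (halohydrin formation) or by thermal decay of the cuprate above about −10 °C; acetylene may also insert twice. The fallback sets out from 3 and 2, comes back at 8, and makes the same two bonds in separate operations. Bromide 3 is alkylated with LiC≡CH·H2NCH2CH2NH2 in DMSO to give 2-(hex-5-yn-1-yl)-1,3-dioxolane F1. Its lithium acetylide (n-BuLi, THF, −78 °C) opens epoxide 2 at the CH2 carbon in the presence of BF3·OEt2 to give (2R)-9-(1,3-dioxolan-2-yl)-1-[(4-methoxybenzyl)oxy]non-4-yn-2-ol F2. Syn-semihydrogenation (H2, Pd/CaCO3 poisoned with Pb(OAc)2, quinoline, EtOAc) should then give 8 with the Z-alkene.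

2. Step 16. Z selectivity at C12=C13 may erode through oxaphosphetane equilibration, the basic ylide may enolise the enal or the ketone, and geometric isomers may be hard to separate. The fallback sets out from 19 and 22, comes back at 26, and takes both alkene geometries from preformed partners. Takai iodo-olefination of 19 (CrCl2, CHI3, THF, 0 °C) gives (6Z,9R,10E)-1-{2,6-bis[(tert-butyldimethylsilyl)oxy]-4-methoxyphenyl}-9-[(tert-butyldiphenylsilyl)oxy]-11-iodoundeca-6,10-dien-1-one F3. Separately, 22 is oxidised with Dess–Martin periodinane to (3Z)-hex-3-enal F4, which Stork–Zhao olefination ((iodomethyl)triphenylphosphonium iodide, NaN(SiMe3)2, THF/DMPU, −78 °C) converts into (1Z,4Z)-1-iodohepta-1,4-diene F5. Iodine–lithium exchange (t-BuLi, Et2O, −78 °C) and quenching with Bu3SnCl give tributyl[(1Z,4Z)-hepta-1,4-dien-1-yl]stannane F6. Stille coupling of F3 with F6 (PdCl2(MeCN)2, DMF, rt) should give 26 with retention at both alkenes.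

3. Step 9. Acid strong enough to cleave both aryl acetals may begin to solvolyse the PMB ether, giving mixtures of partly deprotected material. The fallback sets out from 15, comes back at 18, and removes the PMB group on purpose, which also makes step 11 unnecessary. Methanolic HCl at 55 °C cleaves both MOM groups and the PMB ether to give (6Z,9R)-9-[(tert-butyldiphenylsilyl)oxy]-1-(2,6-dihydroxy-4-methoxyphenyl)-10-hydroxydec-6-en-1-one F7. Silylation of all three hydroxyls (TBSCl, imidazole, DMF) gives (6Z,9R)-1-{2,6-bis[(tert-butyldimethylsilyl)oxy]-4-methoxyphenyl}-10-[(tert-butyldimethylsilyl)oxy]-9-[(tert-butyldiphenylsilyl)oxy]dec-6-en-1-one F8. The primary alkyl silyl ether, far more acid-labile than the aryl silyl ethers and the secondary TBDPS ether, is then cleaved selectively (camphorsulfonic acid cat., MeOH/CH2Cl2, 0 °C) to return 18.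

**Further compounds**

F1 | step 3 | 2-(hex-5-yn-1-yl)-1,3-dioxolane | C#CCCCCC1OCCO1
F2 | step 3 | (2R)-9-(1,3-dioxolan-2-yl)-1-[(4-methoxybenzyl)oxy]non-4-yn-2-ol | COc1ccc(COC[C@H](O)CC#CCCCCC2OCCO2)cc1
F3 | step 16 | (6Z,9R,10E)-1-{2,6-bis[(tert-butyldimethylsilyl)oxy]-4-methoxyphenyl}-9-[(tert-butyldiphenylsilyl)oxy]-11-iodoundeca-6,10-dien-1-one | COc1cc(O[Si](C)(C)C(C)(C)C)c(C(=O)CCCC/C=C\C[C@@H](O[Si](c2ccccc2)(c2ccccc2)C(C)(C)C)/C=C/I)c(O[Si](C)(C)C(C)(C)C)c1
F4 | step 16 | (3Z)-hex-3-enal | CC/C=C\CC=O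
F5 | step 16 | (1Z,4Z)-1-iodohepta-1,4-diene | CC/C=C\C/C=C\I
F6 | step 16 | tributyl[(1Z,4Z)-hepta-1,4-dien-1-yl]stannane | CCCC[Sn](CCCC)(CCCC)/C=C\C/C=C\CC
F7 | step 9 | (6Z,9R)-9-[(tert-butyldiphenylsilyl)oxy]-1-(2,6-dihydroxy-4-methoxyphenyl)-10-hydroxydec-6-en-1-one | COc1cc(O)c(C(=O)CCCC/C=C\C[C@@H](O[Si](c2ccccc2)(c2ccccc2)C(C)(C)C)CO)c(O)c1
F8 | step 9 | (6Z,9R)-1-{2,6-bis[(tert-butyldimethylsilyl)oxy]-4-methoxyphenyl}-10-[(tert-butyldimethylsilyl)oxy]-9-[(tert-butyldiphenylsilyl)oxy]dec-6-en-1-one | COc1cc(O[Si](C)(C)C(C)(C)C)c(C(=O)CCCC/C=C\C[C@@H](O[Si](c2ccccc2)(c2ccccc2)C(C)(C)C)CO[Si](C)(C)C(C)(C)C)c(O[Si](C)(C)C(C)(C)C)c1
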